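**Retrosynthetic overview**
- Ring C is opened at O1–C2 (catalyst-controlled oxa-Michael), giving the 2',4'-dihydroxychalcone abyssinone VI. Ring A of that chalcone is then cut by Diels–Alder/retro-Diels–Alder into a cross-conjugated aryl enynone and the bis-silyl dienol ether of dimedone.
- In the forward direction both events run in one flask. Ring A forms first, ring C second, and the only stereocentre (C2) is set in the ring C closure, which is the last bond formed.
- The enynone comes from a cinnamoyl Weinreb amide and ethynylmagnesium bromide. The amide comes from a Heck reaction of 4-iodo-2,6-diprenylphenol.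
- Ring B is bought as 4-iodophenol, and both prenyl groups are installed by aqueous phenoxide C-alkylation. No protecting groups are carried.

The ring C closure in step 5 is catalysed by an epi-quinidine- or epi-quinine-derived thiourea. The pseudo-enantiomer that gives the (S)-flavanone is identified in a first screen, and nothing else changes with that choice.

**Step 1**
Reactants: 1 4-iodophenol; 2 prenyl bromide (1-bromo-3-methylbut-2-ene)
Product: 4 4-iodo-2,6-bis(3-methylbut-2-en-1-yl)phenol, via mono-prenyl iodophenol 3 (not isolated)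
Conditions: 2 (2.5 equiv), KOH (2.5 equiv), H2O, rt, 24 h
Reagents that add atoms: none
Why: Phenoxide C-alkylation; in water the phenoxide oxygen is heavily solvated, so the soft primary allylic bromide is attacked (SN2, linear prenyl) by the ortho carbons, the para position is blocked by iodine, and mono-prenyl phenol 3 re-enters the same reaction; no stereocentre.

**Step 2**
Reactants: 4 4-iodo-2,6-bis(3-methylbut-2-en-1-yl)phenol; 5 N-methoxy-N-methylacrylamide
Product: 6 (E)-3-[4-hydroxy-3,5-bis(3-methylbut-2-en-1-yl)phenyl]-N-methoxy-N-methylprop-2-enamide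
Conditions: 5 (1.3 equiv), Pd(OAc)2 (3 mol %), P(o-tol)3 (9 mol %), Et3N (2 equiv), PhMe, 95 °C
Reagents that add atoms: none
Why: Mizoroki–Heck reaction; the aryl iodide adds to Pd(0), inserts into the unhindered acrylamide and gives the (E)-alkene by syn β-H elimination, while the trisubstituted prenyl alkenes do not insert and the hindered free phenol is tolerated.

**Step 3**
Reactants: 6 the Weinreb cinnamamide; 7 ethynylmagnesium bromide
Product: 9 (E)-1-[4-hydroxy-3,5-bis(3-methylbut-2-en-1-yl)phenyl]pent-1-en-4-yn-3-one, via bromomagnesium hemiaminal 8 (not isolated)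
Conditions: 7 (3.5 equiv, 0.5 M in THF), THF, 0 °C, 1 h; cannulate into cold 1 M HCl
Reagents that add atoms: none
Why: Weinreb ketone synthesis; one equivalent of 7 deprotonates the phenol, a second adds 1,2 to the amide, the N-methoxy chelate 8 prevents over-addition, and the inverse acidic quench protonates the released amine before it can add to the terminal ynone.

**Step 4**
Reactants: 10 dimedone (5,5-dimethylcyclohexane-1,3-dione)
Product: 12 5,5-dimethyl-1,3-bis(trimethylsilyloxy)cyclohexa-1,3-diene, via mono-silyl enol ether 11 (not isolated)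
Conditions: TMSOTf (2.3 equiv), Et3N (2.6 equiv), Et2O, 0 °C to rt; decant, distil
Reagents that add atoms: trimethylsilyl triflate, C[Si](C)(C)OS(=O)(=O)C(F)(F)F
Why: Soft enolisation/O-silylation; the vinylogous acid is silylated to 11, a second O-silylation gives a symmetrical bis(silyloxy)allyl cation, and Et3N deprotonates this at the flanking CH2, so only the 1,3-diene can form.

**Step 5 (key step)**
Reactants: 9 the enynone; 12 the bis-silyloxy diene
Product: 16 abyssinone IV [(2S)-7-hydroxy-2-[4-hydroxy-3,5-bis(3-methylbut-2-en-1-yl)phenyl]-2,3-dihydro-4H-chromen-4-one], via bicyclo[2.2.2]octadiene adduct 13 (not isolated), via bis-TMS chalcone 14 (not isolated), via abyssinone VI chalcone 15 (not isolated)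
Conditions: 12 (1.5 equiv), PhCl, 130 °C, sealed tube, 14 h; strip volatiles plus excess 12 (80 °C, 0.1 mbar); MeOH, rt, 30 min, evaporate; 9-amino(9-deoxy)epi-quinidine or -epi-quinine 3,5-(CF3)2C6H3-thiourea (20 mol %, pseudo-enantiomer as required for (2S)-16), PhCl, rt, 72–96 h, stop at about 90 % conversion; all in one flask; recrystallise
Reagents that add atoms: none
Why: Proposed new method: diene 12 undergoes a Diels–Alder reaction with the terminal ynone of 9 (its most nucleophilic C-4 bonds to the alkyne CH, the silyloxy-bearing C-1 to the acyl-bearing carbon, and the β-aryl enone and prenyl alkenes are much poorer dienophiles); adduct 13 aromatises by retro-Diels–Alder loss of isobutene, which builds ring A with the 2',4'-dioxygenation pattern (closest known type: resorcinol synthesis from alkynoates or ynones and dimedone-derived bis-silyloxydienes); methanol then frees the two acidic phenols, and the bifunctional catalyst acts as a chalcone-isomerase mimic (thiourea H-bonds the C=O, quinuclidine takes the 2'-OH proton), so the phenoxide closes ring C by 6-endo-trig oxa-Michael addition on the Si face of C-β and sets (2S) (closest known type: cinchona-thiourea-catalysed asymmetric cyclisation of 2'-hydroxychalcones to flavanones); what is new is the telescoping and the unprotected, electron-rich substrate, and because the closure is reversible it is stopped before equilibrium and the ee is upgraded by crystallisation.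

**Compound list**
1 | 4-iodophenol | Oc1ccc(I)cc1 | starting material
2 | prenyl bromide (1-bromo-3-methylbut-2-ene) | CC(C)=CCBr | starting material
3 | 4-iodo-2-(3-methylbut-2-en-1-yl)phenol | CC(C)=CCc1cc(I)ccc1O | intermediate
4 | 4-iodo-2,6-bis(3-methylbut-2-en-1-yl)phenol | CC(C)=CCc1cc(I)cc(CC=C(C)C)c1O | intermediate
5 | N-methoxy-N-methylacrylamide | C=CC(=O)N(C)OC | starting material
6 | (E)-3-[4-hydroxy-3,5-bis(3-methylbut-2-en-1-yl)phenyl]-N-methoxy-N-methylprop-2-enamide | CON(C)C(=O)/C=C/c1cc(CC=C(C)C)c(O)c(CC=C(C)C)c1 | intermediate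
7 | ethynylmagnesium bromide | C#C[Mg]Br | starting material
8 | bis(bromomagnesium) salt of the tetrahedral ethynyl adduct of 6 (racemic at the hemiaminal carbon) | C#CC(O[Mg]Br)(N(C)OC)/C=C/c1cc(CC=C(C)C)c(O[Mg]Br)c(CC=C(C)C)c1 | intermediate
9 | (E)-1-[4-hydroxy-3,5-bis(3-methylbut-2-en-1-yl)phenyl]pent-1-en-4-yn-3-one | C#CC(=O)/C=C/c1cc(CC=C(C)C)c(O)c(CC=C(C)C)c1 | intermediate
10 | dimedone | CC1(C)CC(=O)CC(=O)C1 | starting material
11 | 5,5-dimethyl-3-(trimethylsilyloxy)cyclohex-2-en-1-one | CC1(C)CC(=O)C=C(O[Si](C)(C)C)C1 | intermediate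
12 | 5,5-dimethyl-1,3-bis(trimethylsilyloxy)cyclohexa-1,3-diene | CC1(C)CC(O[Si](C)(C)C)=CC(O[Si](C)(C)C)=C1 | intermediate
13 | (E)-1-[8,8-dimethyl-1,5-bis(trimethylsilyloxy)bicyclo[2.2.2]octa-2,5-dien-2-yl]-3-[4-hydroxy-3,5-bis(3-methylbut-2-en-1-yl)phenyl]prop-2-en-1-one (racemic) | O=C(/C=C/c1cc(CC=C(C)C)c(O)c(CC=C(C)C)c1)C1=CC2C(O[Si](C)(C)C)=CC1(O[Si](C)(C)C)CC2(C)C | intermediate
14 | (E)-1-[2,4-bis(trimethylsilyloxy)phenyl]-3-[4-hydroxy-3,5-bis(3-methylbut-2-en-1-yl)phenyl]prop-2-en-1-one | O=C(/C=C/c1cc(CC=C(C)C)c(O)c(CC=C(C)C)c1)c1ccc(O[Si](C)(C)C)cc1O[Si](C)(C)C | intermediate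
15 | abyssinone VI, (E)-1-(2,4-dihydroxyphenyl)-3-[4-hydroxy-3,5-bis(3-methylbut-2-en-1-yl)phenyl]prop-2-en-1-one | O=C(/C=C/c1cc(CC=C(C)C)c(O)c(CC=C(C)C)c1)c1ccc(O)cc1O | intermediate
16 | abyssinone IV, (2S)-7-hydroxy-2-[4-hydroxy-3,5-bis(3-methylbut-2-en-1-yl)phenyl]-2,3-dihydro-4H-chromen-4-one | CC(C)=CCc1cc([C@@H]2CC(=O)c3ccc(O)cc3O2)cc(CC=C(C)C)c1O | target

**Total step count:** 5. **Longest linear sequence:** 4 (1 → 4 → 6 → 9 → 16).

**Three steps most likely to fail**

Step 5 is the riskiest. The thermal ring A construction has close precedent. The enantioselective closure of an unactivated, electron-rich chalcone with three free phenols may be slow, and its reversibility may hold the ee down. The fallback sets out from 15 and comes back at 16. Chalcone 15, still made by the same one-flask ring A construction, is closed without chiral control (NaOAc, EtOH, reflux) to racemic abyssinone IV F1. F1 is then resolved by catalytic kinetic resolution through asymmetric transfer hydrogenation (RuCl(p-cymene)[(R,R)-TsDPEN], HCO2H/Et3N 5:2, EtOAc, rt, about 52 % conversion). The (R)-ketone is the matched substrate and is reduced to the cis-(2R,4R)-flavan-4-ol F2. The unreacted (S)-ketone 16 is separated from F2 by chromatography. The prenyl alkenes and phenols are inert to this catalyst.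

Step 1 may give too much O-alkylation, mono-prenylation or dienone by-product. The fallback sets out from 1 (with 5) and comes back at 6, replacing phenoxide alkylation with cross-coupling at the cost of one extra step. A Heck reaction of 1 with 5 gives (E)-3-(4-hydroxyphenyl)-N-methoxy-N-methylprop-2-enamide F3. NBS (2.05 equiv, MeCN, 0 °C) brominates both ortho positions to give the 3,5-dibromophenol F4. A double Stille coupling with tributyl(3-methylbut-2-enyl)stannane (Pd(PPh3)4, DMF, 90 °C) then installs both linear prenyl groups and delivers 6.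

Step 3 may suffer from addition of the released amine to the terminal ynone, or from polymerisation. The fallback sets out from 6 and comes back at 9, building the ketone by carbinol oxidation instead of acyl substitution. DIBAL-H (2.2 equiv, THF, −78 °C) reduces 6 to (E)-3-[4-hydroxy-3,5-bis(3-methylbut-2-en-1-yl)phenyl]prop-2-enal F5. Addition of 7 (2.5 equiv, THF, 0 °C) gives the racemic allylic–propargylic alcohol (E)-1-aryl-pent-1-en-4-yn-3-ol F6. Parikh–Doering oxidation (SO3·pyridine, DMSO, iPr2NEt, 0 °C) converts F6 to 9 with no nucleophilic amine present.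

**Further compounds**
F1 | step 5 | racemic abyssinone IV | CC(C)=CCc1cc(C2CC(=O)c3ccc(O)cc3O2)cc(CC=C(C)C)c1O
F2 | step 5 | (2R,4R)-2-[4-hydroxy-3,5-bis(3-methylbut-2-en-1-yl)phenyl]chromane-4,7-diol (2,4-cis) | CC(C)=CCc1cc([C@H]2C[C@@H](O)c3ccc(O)cc3O2)cc(CC=C(C)C)c1O
F3 | step 1 | (E)-3-(4-hydroxyphenyl)-N-methoxy-N-methylprop-2-enamide | CON(C)C(=O)/C=C/c1ccc(O)cc1
F4 | step 1 | (E)-3-(3,5-dibromo-4-hydroxyphenyl)-N-methoxy-N-methylprop-2-enamide | CON(C)C(=O)/C=C/c1cc(Br)c(O)c(Br)c1
F5 | step 3 | (E)-3-[4-hydroxy-3,5-bis(3-methylbut-2-en-1-yl)phenyl]prop-2-enal | O=C/C=C/c1cc(CC=C(C)C)c(O)c(CC=C(C)C)c1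
F6 | step 3 | (E)-1-[4-hydroxy-3,5-bis(3-methylbut-2-en-1-yl)phenyl]pent-1-en-4-yn-3-ol (racemic) | C#CC(O)/C=C/c1cc(CC=C(C)C)c(O)c(CC=C(C)C)c1
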